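**Plan**

- **Cuts:** (1) The lactone O–C8 bond and the C9 hydroxyl are traced to an 8α,9α-epoxide and so to a C8=C9 alkene, with the O6 angelate and C13 removed as appendages. (2) C8=C9 goes back to two aldehydes. (3) C6–C7 is a syn aldol bond. (4) C10–CH3 comes from a conjugate methylation. (5) C1–C10 and C4–C5 come from a furan Diels–Alder reaction.
- **Enabling feature:** C8 and C9 are neighbouring carbons of ring B, and both carry oxygen in a trans-diaxial array (8β lactone oxygen, 9α hydroxyl). Anti opening of an epoxide leaves exactly this pattern. Both carbons can therefore begin as formyl carbons, one at the end of the chain on C5 and one on quaternary C10, where it cannot enolise.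
- **Forward order:** ring A with its C1–O–C4 bridge (an oxanorbornane) is made first. The C6–C7(–C11–C12)–C8 chain is then built on C5, and ring B is closed by reductive C8–C9 coupling. C13 and the angelate follow, and the γ-lactone comes last.
- **Stereochemistry:** exo-face cuprate attack sets C10 relative to C1 and C4. Base equilibration drained by selective hydrolysis sets C5 (trans). (S)-4-Benzyloxazolidinone sets C6 and C7. Because the two antipodes of the racemic aldehyde give separable diastereomers, it also selects the absolute configuration of C1, C4, C5 and C10. α-Face epoxidation and anti opening set C8 and C9.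

Key step: step 13

Remark on numbering: atom numbers are the eudesmane numbers of the target. Ring A is C1–C5 and C10 with oxygen bridging C1 and C4, ring B is C5–C10, and C11–C13 is the lactone arm. α/β refer to the usual drawing with the C10 methyl β. On the oxanorbornane, exo means syn to the oxygen bridge.

Assumption: all bicyclic compounds before the aldol step are racemates, drawn as the enantiomer that is carried on. The two aldol diastereomers of step 9 are taken to be separable on silica gel and to be told apart by X-ray analysis.

**Step 1**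
Reactants: 1 2-methylfuran; 2 dimethyl acetylenedicarboxylate
Product: 3 dimethyl 1-methyl-7-oxabicyclo[2.2.1]hepta-2,5-diene-2,3-dicarboxylate (racemate)
Conditions: neat, 25 → 40 °C, 48 h
Reagents that add atoms: none
Why: Thermal Diels–Alder reaction of an electron-rich furan with a doubly activated alkyne, which forms C1–C10 and C4–C5, closes ring A with its oxygen bridge and creates the bridgeheads C1 and C4, whose relative configuration is fixed by the bridge.

**Step 2**
Reactants: 3 oxanorbornadiene diester
Product: 4 dimethyl 1-methyl-7-oxabicyclo[2.2.1]hept-2-ene-2,3-dicarboxylate (racemate)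
Conditions: H2 (1 atm, stopped after one equivalent), Pd/C, EtOAc, rt
Reagents that add atoms: none
Why: Chemoselective catalytic hydrogenation, in which the strained disubstituted C2=C3 alkene reacts far faster than the tetrasubstituted ene-diester and saturation also closes the retro-Diels–Alder path.

**Step 3**
Reactants: 4 oxanorbornene diester
Product: 6 dimethyl 1,3-exo-dimethyl-7-oxabicyclo[2.2.1]heptane-2-endo,3-endo-dicarboxylate (racemate), via silyl ketene acetal 5 (not isolated)
Conditions: Me2CuLi (from MeLi, CuI), Me3SiCl, Et2O, −78 → −30 °C; then AcOH–H2O–THF, 0 °C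
Reagents that add atoms: lithium dimethylcuprate, [Li+].C[Cu-]C
Why: Chlorosilane-accelerated organocuprate conjugate addition to a strained ene-diester, in which methyl arrives on the exo face and at C10 (the alkene carbon next to the unsubstituted bridgehead C1, because the C4 methyl screens C5), Me3SiCl traps the C5 enolate as 5 before it can expel the bridge oxygen, and exo protonation on hydrolysis should leave the C5 ester endo, to be corrected in step 4.

**Step 4**
Reactants: 6 cis diester
Product: 8 3-endo-(methoxycarbonyl)-1,3-exo-dimethyl-7-oxabicyclo[2.2.1]heptane-2-exo-carboxylic acid (racemate), via trans diester 7 (not isolated)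
Conditions: NaOMe (0.2 equiv), MeOH, reflux; then KOH (1.1 equiv), H2O, reflux; then 1 M HCl
Reagents that add atoms: potassium hydroxide, [K+].[OH-]
Why: Base equilibration of an enolisable ester followed by selective saponification, in which C5 epimerises to put its carboxyl exo (H5 endo, trans to the endo ester on C10) and only this exposed secondary ester is hydrolysed while the neopentyl endo ester on quaternary C10 stays, so hydrolysis drains the epimer equilibrium into the trans series.

**Step 5**
Reactants: 8 trans half-acid
Product: 10 methyl 2-exo-[methoxy(methyl)carbamoyl]-1,3-exo-dimethyl-7-oxabicyclo[2.2.1]heptane-3-endo-carboxylate (racemate), via acid chloride 9 (not isolated)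
Conditions: (COCl)2, cat. DMF, CH2Cl2, 0 °C → rt, concentrate; then MeNH(OMe)·HCl, pyridine, CH2Cl2, 0 °C
Reagents that add atoms: N,O-dimethylhydroxylamine hydrochloride, CNOC.Cl
Why: Weinreb amide formation by way of the acid chloride, with pyridine in place of a trialkylamine so that ketene formation and loss of the C5 configuration are avoided.

**Step 6**
Reactants: 10 Weinreb amide ester
Product: 11 3-endo-(hydroxymethyl)-1,3-exo-dimethyl-7-oxabicyclo[2.2.1]heptane-2-exo-carbaldehyde (racemate)
Conditions: LiAlH4, THF, −40 → 0 °C; aqueous work-up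
Reagents that add atoms: none
Why: Hydride reduction in which the N-methoxy-N-methylamide halts at its chelated tetrahedral intermediate (released as the C6 aldehyde only on work-up) while the C9 ester goes to the primary alcohol, so the two carbonyl carbons are differentiated in one operation, and a trans-fused lactol is too strained to form.

**Step 7**
Reactants: 11 hydroxy aldehyde
Product: 12 (2-exo-formyl-1,3-exo-dimethyl-7-oxabicyclo[2.2.1]heptan-3-endo-yl)methyl acetate (racemate)
Conditions: Ac2O, pyridine, cat. DMAP, CH2Cl2, 0 °C
Reagents that add atoms: acetic anhydride, CC(=O)OC(C)=O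
Why: DMAP-catalysed acetylation masks the neopentyl C9 alcohol with a group that tolerates boron aldol and silyl triflate chemistry and falls later together with the auxiliary.

**Step 8**
Reactants: 13 4-tert-butoxy-4-oxobutanoic acid (mono-tert-butyl succinate); 14 (S)-4-benzyl-2-oxazolidinone
Product: 16 tert-butyl 4-[(S)-4-benzyl-2-oxooxazolidin-3-yl]-4-oxobutanoate, via mixed pivalic anhydride 15 (not isolated)
Conditions: PivCl, Et3N, THF, −20 °C; then LiCl, 14, −20 °C → rt
Reagents that add atoms: none
Why: N-acylation of an oxazolidinone through a mixed pivalic anhydride, attack taking place at the unhindered succinyl carbonyl.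

**Step 9**
Reactants: 12 acetoxy aldehyde (racemate); 16 succinyl imide
Product: 19 syn aldol adduct (6R,7S; 6α-OH; 7β-CH2CO2tBu; C8 = imide carbonyl; bicycle configured as in the target), via boron enolate 17 (not isolated), via boron aldolate 18 (not isolated)
Conditions: 16, Bu2BOTf, Et3N, CH2Cl2, −78 → 0 °C; 12, −78 → 0 °C; pH 7 buffer, MeOH, H2O2, 0 °C; chromatography
Reagents that add atoms: none
Why: Evans syn aldol reaction, in which the (Z)-boron enolate reacts through a chair Zimmerman–Traxler transition state on the face left open by the benzyl group, forming C6–C7 and setting 6R and 7S whichever antipode of the aldehyde reacts, so racemic 12 gives two adducts that differ at the contiguous C5/C6 pair and 19 is separated from its diastereomer.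

**Step 10**
Reactants: 19 aldol adduct
Product: 20 6-O-tert-butyldimethylsilyl ether of 19
Conditions: TBSOTf, 2,6-lutidine, CH2Cl2, 0 °C
Reagents that add atoms: tert-butyldimethylsilyl triflate, CC(C)(C)[Si](C)(C)OS(=O)(=O)C(F)(F)F
Why: Silylation of a hindered secondary alcohol with a silyl triflate and a non-nucleophilic base, kept short and cold to spare the tert-butyl ester, blocks retro-aldol cleavage and lactonisation of O6 onto C12.

**Step 11**
Reactants: 20 silylated imide
Product: 21 C8,C9-diol (6α-OTBS; 7β-CH2CO2tBu; CH2OH at C7 and endo on C10)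
Conditions: LiBH4, MeOH (additive), Et2O–THF, 0 °C → rt; cold aq NH4Cl
Reagents that add atoms: none
Why: Reductive removal of the oxazolidinone with LiBH4 (hydride attack at the exocyclic imide carbonyl) gives the C8 alcohol, the same reagent cleaves the C9 acetate, the tert-butyl ester is inert to LiBH4 at this temperature, and the cold neutral quench avoids lactonisation of O8 onto C12.

**Step 12**
Reactants: 21 diol
Product: 22 dialdehyde (endo formyl C9 on C10; exo chain C6(OTBS)–C7(CH2CO2tBu)–C8HO on C5)
Conditions: Dess–Martin periodinane (excess), CH2Cl2, 0 °C → rt; used at once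
Reagents that add atoms: none
Why: Dess–Martin oxidation of both primary alcohols under neutral conditions keeps the C7 configuration and the β-silyloxy group, and the excess of oxidant takes both alcohols on before a seven-membered lactol can intervene.

**Step 13**
Reactants: 22 dialdehyde
Product: 24 tricyclic C8=C9 alkene (ring B trans-fused to the oxanorbornane; 6α-OTBS; 7β-CH2CO2tBu), via titanium pinacolate 23 (not isolated)
Conditions: TiCl3(DME)1.5, Zn–Cu, DME, reflux 5 h; 22 in DME by syringe pump over 30 h (high dilution); reflux 5 h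
Reagents that add atoms: none
Why: Low-valent titanium made from TiCl3(DME)1.5 and Zn–Cu transfers one electron to each formyl group, the C8 and C9 ketyls held on the metal couple to the titanium pinacolate 23, and at reflux both C–O bonds break to leave the alkene 24. The closest known reaction type is the intramolecular McMurry coupling of 1,6-dialdehydes to cyclohexenes, which also reaches strained cycloalkenes. Ring B, a six-membered carbocycle, closes by head-to-head union of two trigonal carbonyl carbons, one on the exo chain at C5 and one endo on C10, so it is trans-fused to the oxanorbornane; the strain is paid for by the very strong Ti–O bonds formed, and the C–C bond itself is made at the less strained sp3 diolate stage. No stereocentre is created, because C8 and C9 end as sp2 carbons, and C5, C6, C7 and C10 are spectators: C10 is quaternary, and C7 is spared epimerisation and loss of the C6 silyloxy group because each portion of 22 is reduced as soon as it enters the flask. The step needs intramolecular over intermolecular coupling, secured by slow addition at high dilution, and aldehyde over ester reduction, secured by the much slower reaction of the tert-butyl ester, whose coupling with either aldehyde would in addition need a four- or seven-membered ring.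

**Step 14**
Reactants: 24 alkene ester
Product: 26 C11-(dimethylaminomethyl) ester (C11 epimers), via lithium enolate 25 (not isolated)
Conditions: LiN(iPr)2, THF, −78 °C; CH2=NMe2 I (Eschenmoser's salt), −78 °C → rt
Reagents that add atoms: N,N-dimethylmethyleneiminium iodide, C=[N+](C)C.[I-]
Why: Ester enolate Mannich reaction with Eschenmoser's salt brings in C13; C11 is the only acidic position, no leaving group sits β to it, and its new stereocentre is of no consequence because it becomes sp2 in the next step.

**Step 15**
Reactants: 26 Mannich base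
Product: 28 tert-butyl acrylate (C11=C13; 6α-OTBS; C8=C9), via ammonium iodide 27 (not isolated)
Conditions: MeI, CH2Cl2, rt; then DBU, 0 °C
Reagents that add atoms: none
Why: Exhaustive N-methylation and E1cB (Hofmann-type) loss of trimethylamine, the standard second half of an α-methylenation, kept cold and short so that the doubly allylic C7–H is not touched.

**Step 16**
Reactants: 28 silyl ether
Product: 29 6α-alcohol
Conditions: HF·pyridine, pyridine–THF, 0 °C → rt
Reagents that add atoms: none
Why: Fluoride cleavage of the silyl ether under mildly acidic conditions, chosen so that no alkoxide forms that could add to the acrylate or lactonise onto C12, while the tert-butyl ester and the alkenes are inert.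

**Step 17**
Reactants: 29 6α-alcohol; 30 angelic acid
Product: 32 6α-angelate, via mixed trichlorobenzoic anhydride 31 (not isolated)
Conditions: 30, 2,4,6-trichlorobenzoyl chloride, Et3N, toluene, rt; then 29, 80 °C (no DMAP)
Reagents that add atoms: none
Why: Yamaguchi-type esterification through the mixed anhydride without a nucleophilic catalyst, the established way to transfer an angeloyl group without Z to E isomerisation, and O6 is the only hydroxyl present because O9 does not yet exist.

**Step 18**
Reactants: 32 triene
Product: 33 8α,9α-epoxide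
Conditions: mCPBA, CH2Cl2, 0 °C
Reagents that add atoms: 3-chloroperoxybenzoic acid, O=C(OO)c1cccc(Cl)c1
Why: Prilezhaev epoxidation, in which only the strained, electron-rich cis C8=C9 bond reacts (acrylate and angelate are electron-poor) and the peracid comes from the α face because the β face is covered by the axial C10 methyl next to C9 and by the 7β arm next to C8, which sets both epoxide carbons.

**Step 19**
Reactants: 33 epoxy tert-butyl ester
Product: 34 target (1β,4β-epoxy-6α-angeloyloxy-9α-hydroxy-5αH,7αH,8αH-eudesm-11(13)-en-12,8β-olide)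
Conditions: 20% CF3CO2H in CH2Cl2, 0 °C → rt
Reagents that add atoms: none
Why: Acid-induced lactonisation of an epoxy tert-butyl ester, in which the C12 carbonyl oxygen, held on the β face by C7, attacks the protonated epoxide at C8 in a 5-exo, anti, trans-diaxial (Fürst–Plattner) opening with loss of isobutene, which inverts C8 to 8β-O, leaves the epoxide oxygen as the 9α-hydroxyl and closes the cis-fused α-methylene-γ-lactone.

**Compound list**

1 | 2-methylfuran | Cc1ccco1 | starting material
2 | dimethyl acetylenedicarboxylate | COC(=O)C#CC(=O)OC | starting material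
3 | dimethyl 1-methyl-7-oxabicyclo[2.2.1]hepta-2,5-diene-2,3-dicarboxylate (racemate) | COC(=O)C1[C@H]2C=C[C@](C)(O2)C=1C(=O)OC | intermediate
4 | dimethyl 1-methyl-7-oxabicyclo[2.2.1]hept-2-ene-2,3-dicarboxylate (racemate) | COC(=O)C1[C@H]2CC[C@](C)(O2)C=1C(=O)OC | intermediate
5 | silyl ketene acetal at C5/C6, exo methyl on C10 (racemate, not isolated) | COC(=O)[C@@]1(C)[C@H]2CC[C@](C)(O2)C1=C(OC)O[Si](C)(C)C | intermediate
6 | cis diester: 3-exo-methyl, 2-endo and 3-endo esters (racemate) | COC(=O)[C@@]1(C)[C@H]2CC[C@](C)(O2)[C@H]1C(=O)OC | intermediate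
7 | trans diester: 3-exo-methyl, 2-exo and 3-endo esters (racemate, not isolated) | COC(=O)[C@@]1(C)[C@H]2CC[C@](C)(O2)[C@@H]1C(=O)OC | intermediate
8 | trans half-acid: 2-exo-CO2H, 3-endo-CO2Me (racemate) | COC(=O)[C@@]1(C)[C@H]2CC[C@](C)(O2)[C@@H]1C(=O)O | intermediate
9 | acid chloride of 8 (racemate, not isolated) | COC(=O)[C@@]1(C)[C@H]2CC[C@](C)(O2)[C@@H]1C(=O)Cl | intermediate
10 | Weinreb amide at C6, methyl ester at C9 (racemate) | COC(=O)[C@@]1(C)[C@H]2CC[C@](C)(O2)[C@@H]1C(=O)N(C)OC | intermediate
11 | hydroxy aldehyde: exo C6 formyl on C5, endo C9 CH2OH on C10 (racemate) | OC[C@@]1(C)[C@H]2CC[C@](C)(O2)[C@@H]1C=O | intermediate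
12 | acetoxy aldehyde (racemate) | CC(=O)OC[C@@]1(C)[C@H]2CC[C@](C)(O2)[C@@H]1C=O | intermediate
13 | 4-tert-butoxy-4-oxobutanoic acid | CC(C)(C)OC(=O)CCC(=O)O | starting material
14 | (S)-4-benzyl-2-oxazolidinone | O=C1N[C@@H](Cc2ccccc2)CO1 | starting material
15 | mixed pivalic anhydride of 13 (not isolated) | CC(C)(C)OC(=O)CCC(=O)OC(=O)C(C)(C)C | intermediate
16 | tert-butyl 4-[(S)-4-benzyl-2-oxooxazolidin-3-yl]-4-oxobutanoate | CC(C)(C)OC(=O)CCC(=O)N1[C@@H](Cc2ccccc2)COC1=O | intermediate
17 | (Z)-dibutylboron enolate of 16 (not isolated) | CCCCB(CCCC)O/C(=C\CC(=O)OC(C)(C)C)N1[C@@H](Cc2ccccc2)COC1=O | intermediate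
18 | dibutylboron aldolate (not isolated) | CC(=O)OC[C@@]1(C)[C@H]2CC[C@](C)(O2)[C@@H]1[C@@H](OB(CCCC)CCCC)[C@H](CC(=O)OC(C)(C)C)C(=O)N1[C@@H](Cc2ccccc2)COC1=O | intermediate
19 | syn aldol adduct (6R,7S) | CC(=O)OC[C@@]1(C)[C@H]2CC[C@](C)(O2)[C@@H]1[C@@H](O)[C@H](CC(=O)OC(C)(C)C)C(=O)N1[C@@H](Cc2ccccc2)COC1=O | intermediate
20 | 6-O-TBS ether of 19 | CC(=O)OC[C@@]1(C)[C@H]2CC[C@](C)(O2)[C@@H]1[C@@H](O[Si](C)(C)C(C)(C)C)[C@H](CC(=O)OC(C)(C)C)C(=O)N1[C@@H](Cc2ccccc2)COC1=O | intermediate
21 | C8,C9-diol | OC[C@@]1(C)[C@H]2CC[C@](C)(O2)[C@@H]1[C@@H](O[Si](C)(C)C(C)(C)C)[C@H](CC(=O)OC(C)(C)C)CO | intermediate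
22 | C8,C9-dialdehyde | O=C[C@@]1(C)[C@H]2CC[C@](C)(O2)[C@@H]1[C@@H](O[Si](C)(C)C(C)(C)C)[C@H](CC(=O)OC(C)(C)C)C=O | intermediate
23 | titanium 8,9-pinacolate, surface-bound, drawn as the cyclic diolate (not isolated) | CC(C)(C)OC(=O)C[C@@H]1C2O[Ti]OC2[C@@]3(C)[C@H]4CC[C@](C)(O4)[C@@H]3[C@H]1O[Si](C)(C)C(C)(C)C | intermediate
24 | tricyclic C8=C9 alkene | CC(C)(C)OC(=O)C[C@@H]1C=C[C@@]2(C)[C@H]3CC[C@](C)(O3)[C@@H]2[C@H]1O[Si](C)(C)C(C)(C)C | intermediate
25 | lithium enolate of 24 (not isolated) | CC(C)(C)OC(O[Li])=C[C@@H]1C=C[C@@]2(C)[C@H]3CC[C@](C)(O3)[C@@H]2[C@H]1O[Si](C)(C)C(C)(C)C | intermediate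
26 | C11-(dimethylaminomethyl) ester (C11 epimers) | CN(C)CC(C(=O)OC(C)(C)C)[C@@H]1C=C[C@@]2(C)[C@H]3CC[C@](C)(O3)[C@@H]2[C@H]1O[Si](C)(C)C(C)(C)C | intermediate
27 | trimethylammonium iodide of 26 (not isolated) | C[N+](C)(C)CC(C(=O)OC(C)(C)C)[C@@H]1C=C[C@@]2(C)[C@H]3CC[C@](C)(O3)[C@@H]2[C@H]1O[Si](C)(C)C(C)(C)C.[I-] | intermediate
28 | tert-butyl acrylate, 6α-OTBS | C=C(C(=O)OC(C)(C)C)[C@@H]1C=C[C@@]2(C)[C@H]3CC[C@](C)(O3)[C@@H]2[C@H]1O[Si](C)(C)C(C)(C)C | intermediate
29 | tert-butyl acrylate, 6α-OH | C=C(C(=O)OC(C)(C)C)[C@@H]1C=C[C@@]2(C)[C@H]3CC[C@](C)(O3)[C@@H]2[C@H]1O | intermediate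
30 | angelic acid | C/C=C(/C)C(=O)O | starting material
31 | angelic 2,4,6-trichlorobenzoic anhydride (not isolated) | C/C=C(/C)C(=O)OC(=O)c1c(Cl)cc(Cl)cc1Cl | intermediate
32 | 6α-angelate | C=C(C(=O)OC(C)(C)C)[C@@H]1C=C[C@@]2(C)[C@H]3CC[C@](C)(O3)[C@@H]2[C@H]1OC(=O)/C(C)=C\C | intermediate
33 | 8α,9α-epoxide | C=C(C(=O)OC(C)(C)C)[C@@H]1[C@H]2O[C@H]2[C@@]3(C)[C@H]4CC[C@](C)(O4)[C@@H]3[C@H]1OC(=O)/C(C)=C\C | intermediate
34 | CNP0328162.1 | C=C1C(=O)O[C@H]2[C@@H]1[C@H](OC(=O)/C(C)=C\C)[C@@H]1[C@@](C)([C@@H]2O)[C@H]2CC[C@]1(C)O2 | target

**Step count**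

Total steps: 19. Longest linear sequence: 18 (steps 1–7 and 9–19).

**Steps most likely to fail**

**Step 13.**
- *What may go wrong:* the coupling may halt at the diolate, because a rigid trans-fused ring cannot offer both oxygens to the metal. Intermolecular coupling, or elimination of the C6 silyloxy group under the Lewis-acidic conditions, may also outrun ring closure.
- *Fallback:* the same bond and ring are made at the diol level, setting out from 22.
  - SmI2 (THF, tBuOH, −78 °C → rt) should give, by pinacol cyclisation with divalent samarium, the cis-8α,9α-diol F1. The diol is expected anti to the 7β arm.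
  - Thiocarbonyldiimidazole (toluene, 80 °C) should convert it into the cyclic thionocarbonate F2.
  - A Corey–Winter fragmentation (P(OMe)3, reflux), a concerted syn cycloreversion suited to strained alkenes, comes back to the route at 24.

**Step 3.**
- *What may go wrong:* methyl may attack the wrong alkene carbon, electron transfer may reduce the ene-diester without methyl transfer, or the C5 enolate may expel the bridge oxygen. The last of these is also a threat during the equilibration of step 4.
- *Fallback:* the trans array is set kinetically by two exo-face bond formations, setting out from 1.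
  - A Diels–Alder reaction with methyl (E)-3-nitroacrylate should give methyl 4-methyl-3-nitro-7-oxabicyclo[2.2.1]hept-5-ene-2-carboxylate F3. The nitro group directs the regiochemistry, so the nitro-bearing carbon ends next to the methyl-bearing bridgehead.
  - Hydrogenation (H2, Pd/C) should give the saturated nitro ester F4.
  - DBU removes nitrous acid to give methyl 4-methyl-7-oxabicyclo[2.2.1]hept-2-ene-2-carboxylate F5.
  - A vinyl cuprate (CH2=CHMgBr, CuI, THF, −78 °C) adds to C5 from the exo face. The C10 enolate is methylated cold with MeI, again from the exo face, to give the exo-vinyl exo-methyl endo-ester F6.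
  - Ozonolysis (O3; Me2S) gives the C6 aldehyde F7, and NaClO2 oxidation comes back to the route at 8.

**Step 17.**
- *What may go wrong:* acyl transfer to the crowded 6α-hydroxyl may be slow. Z to E isomerisation of the activated angelate, or lactonisation of O6 onto C12, may then take over.
- *Fallback:* the angelate double bond is built on the molecule, setting out from 29.
  - Esterification with 2-[bis(2,2,2-trifluoroethoxy)phosphoryl]propanoic acid (DCC, DMAP, CH2Cl2) should give the 6α-phosphonopropionate F8.
  - A Z-selective Still–Gennari olefination with acetaldehyde (KN(SiMe3)2, 18-crown-6, THF, −78 °C) comes back to the route at 32. The phosphonate is by far the most acidic site.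

**Further compounds**

F1 | step 13 | cis-8α,9α-diol (6α-OTBS, 7β-CH2CO2tBu) | CC(C)(C)OC(=O)C[C@@H]1[C@@H](O)[C@@H](O)[C@@]2(C)[C@H]3CC[C@](C)(O3)[C@@H]2[C@H]1O[Si](C)(C)C(C)(C)C
F2 | step 13 | 8α,9α-cyclic thionocarbonate | CC(C)(C)OC(=O)C[C@@H]1[C@H]2OC(=S)O[C@H]2[C@@]3(C)[C@H]4CC[C@](C)(O4)[C@@H]3[C@H]1O[Si](C)(C)C(C)(C)C
F3 | step 3 | methyl 4-methyl-3-nitro-7-oxabicyclo[2.2.1]hept-5-ene-2-carboxylate (racemate, 2,3-trans, endo/exo mixture) | COC(=O)C1[C@H]2C=C[C@](C)(O2)C1[N+](=O)[O-]
F4 | step 3 | methyl 4-methyl-3-nitro-7-oxabicyclo[2.2.1]heptane-2-carboxylate (racemate) | COC(=O)C1[C@H]2CC[C@](C)(O2)C1[N+](=O)[O-]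
F5 | step 3 | methyl 4-methyl-7-oxabicyclo[2.2.1]hept-2-ene-2-carboxylate (racemate) | COC(=O)C1[C@H]2CC[C@](C)(O2)C=1
F6 | step 3 | methyl 2-exo,4-dimethyl-3-exo-vinyl-7-oxabicyclo[2.2.1]heptane-2-endo-carboxylate (racemate) | COC(=O)[C@@]1(C)[C@H]2CC[C@](C)(O2)[C@@H]1C=C
F7 | step 3 | methyl 3-exo-formyl-2-exo,4-dimethyl-7-oxabicyclo[2.2.1]heptane-2-endo-carboxylate (racemate) | COC(=O)[C@@]1(C)[C@H]2CC[C@](C)(O2)[C@@H]1C=O
F8 | step 17 | 6α-[2-bis(2,2,2-trifluoroethoxy)phosphorylpropanoate] of 29 | C=C(C(=O)OC(C)(C)C)[C@@H]1C=C[C@@]2(C)[C@H]3CC[C@](C)(O3)[C@@H]2[C@H]1OC(=O)C(C)P(=O)(OCC(F)(F)F)OCC(F)(F)F
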